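**Retrosynthetic overview**
1. The acetate comes from the 12‑hydroxy‑11,14‑quinone, the quinone from an 11,12,14‑trimethoxy arene (ring C, bought as 1,2,4‑trimethoxybenzene), and the C19–O–C20 lactone from reduction of a C20 aldehyde next to the axial C19 ester.
2. Key disconnection: C5–C10 and C7–C8 are cut together, which opens rings A and B to an acyclic enal/enol ether chain on the arene (20); one acid‑triggered cationic cascade closes ring A, then ring B, and leaves the C6=C7 olefin and the C20 aldehyde.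
3. Enabling feature: the C10=C20 methyl enol ether on ring C makes C10 and, through the arene, C8 (the only free ring position, para to the C12 and ortho to the C14 methoxy group) a 1,3‑bis‑nucleophile; the enal C5=C6–C7=O is the matching 1,3‑bis‑electrophile, and the C1–C3 tether makes the first closure six‑membered.
4. The chain comes from (S)‑methyl 1‑methyl‑2‑oxocyclohexanecarboxylate by ozonolytic ring cleavage, which keeps the quaternary centre C4 (the only pre‑set stereocentre) and turns the ring carbons into C10, C1–C3, C4 and C5; aryllithium addition and two Wittig reactions complete it.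
5. Ring order: ring C (bought) → ring A → ring B (same operation) → lactone → quinone.

Key step: step 12

Remark: positions are named by abietane numbering (C4 = quaternary methyl/carboxyl carbon, C5 = ring‑fusion CH, C10 = quaternary ring‑fusion carbon, C19 = carboxyl carbon on C4, C20 = oxygenated carbon on C10); tert‑butyl valinate is bought as its hydrochloride and set free before use.

**Step 1**
Reactants: 1 1,2,4‑trimethoxybenzene
Product: 3 2‑(2,3,6‑trimethoxyphenyl)propan‑2‑ol, via 2,3,6‑trimethoxyphenyllithium 2 (not isolated)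
Conditions: n‑BuLi, THF, 0 → 23 °C; acetone, −78 → 23 °C; H2O
Reagents that add atoms: acetone, CC(C)=O
Why: Directed ortho‑metalation takes place at the ring position flanked by two methoxy groups, and the aryllithium adds to acetone (1,2‑addition).

**Step 2**
Reactants: 3 2‑(2,3,6‑trimethoxyphenyl)propan‑2‑ol
Product: 4 2‑isopropyl‑1,3,4‑trimethoxybenzene
Conditions: Et3SiH, CF3CO2H, CH2Cl2, 0 → 23 °C
Reagents that add atoms: none
Why: Ionic hydrogenation, in which the tertiary benzylic alcohol ionises readily next to the electron‑rich ring and the cation is reduced by the silane.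

**Step 3**
Reactants: 5 methyl 2‑oxocyclohexane‑1‑carboxylate; 6 tert‑butyl L‑ or D‑valinate, the enantiomer chosen together with the donor ligand of step 4 to give (S)‑10
Product: 7 methyl 2‑[(1‑tert‑butoxy‑3‑methyl‑1‑oxobutan‑2‑yl)amino]cyclohex‑1‑ene‑1‑carboxylate
Conditions: AcOH (cat.), toluene, reflux, Dean–Stark
Reagents that add atoms: none
Why: Condensation of a β‑keto ester with a primary amine should give the hydrogen‑bonded enamino ester (vinylogous carbamate), with the valine stereocentre untouched.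

**Step 4**
Reactants: 7 enamino ester
Product: 10 methyl (1S)‑1‑methyl‑2‑oxocyclohexane‑1‑carboxylate, via lithio enamine 8 (not isolated), via methylated imine 9 (not isolated)
Conditions: LiN(iPr)2, toluene, −78 °C; MeI, donor ligand (HMPA or THF/1,3‑dioxolane, whichever gives the S series), −78 → −40 °C; 1 M HCl, 0 °C
Reagents that add atoms: iodomethane, CI; water, O
Why: Asymmetric alkylation of a chiral chelated lithio enamine, in which lithium is held by nitrogen and the tert‑butyl ester carbonyl, the isopropyl group of the auxiliary shields one face so that methyl iodide sets the quaternary centre C4 as S, and mild hydrolysis of the imine returns the ketone and the auxiliary.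

**Step 5**
Reactants: 10 methyl (1S)‑1‑methyl‑2‑oxocyclohexane‑1‑carboxylate
Product: 11 methyl (1S)‑1‑methyl‑2‑[(trimethylsilyl)oxy]cyclohex‑2‑ene‑1‑carboxylate
Conditions: Me3SiOTf, Et3N, CH2Cl2, 0 °C
Reagents that add atoms: trimethylsilyl trifluoromethanesulfonate, C[Si](C)(C)OS(=O)(=O)C(F)(F)F
Why: Soft enolisation and O‑silylation can go only toward C10 because C4 is quaternary, so a single silyl enol ether should form.

**Step 6**
Reactants: 11 silyl enol ether
Product: 13 (2S)‑2‑(methoxycarbonyl)‑2‑methyl‑6‑oxohexanoic acid, via trimethylsilyl ester 12 (not isolated)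
Conditions: O3, CH2Cl2, −78 °C; Me2S, −78 → 23 °C; aqueous work‑up
Reagents that add atoms: ozone, [O-][O+]=O
Why: Ozonolysis of the silyl enol ether cleaves the ring C5=C10 bond (oxidative C–C cleavage) into a carboxylic acid (C5) and an aldehyde (C10) without touching the quaternary centre C4, which has no enolisable hydrogen.

**Step 7**
Reactants: 4 2‑isopropyl‑1,3,4‑trimethoxybenzene; 13 aldehyde acid
Product: 15 (2S)‑6‑hydroxy‑6‑(4‑isopropyl‑2,3,5‑trimethoxyphenyl)‑2‑(methoxycarbonyl)‑2‑methylhexanoic acid (both C6 epimers), via 4‑isopropyl‑2,3,5‑trimethoxyphenyllithium 14 (not isolated)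
Conditions: 4 (2.2 equiv), n‑BuLi (2.1 equiv), TMEDA, THF, 0 °C; 13, −78 → −40 °C; 1 M HCl
Reagents that add atoms: none
Why: Directed ortho‑metalation should remove the ring hydrogen next to the veratrole‑type methoxy group (the other methoxy group is buttressed by the isopropyl group and cannot direct), and the aryllithium, after one equivalent has formed the lithium carboxylate, adds to the aldehyde (1,2‑addition) faster than to the hindered ester, giving a carbinol centre that is erased in step 8.

**Step 8**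
Reactants: 15 hydroxy acid
Product: 16 (2S)‑6‑(4‑isopropyl‑2,3,5‑trimethoxyphenyl)‑2‑(methoxycarbonyl)‑2‑methyl‑6‑oxohexanoic acid
Conditions: 1,1,1‑triacetoxy‑1,1‑dihydro‑1,2‑benziodoxol‑3(1H)‑one (DMP), CH2Cl2, 23 °C
Reagents that add atoms: none
Why: Oxidation of the benzylic secondary alcohol with the hypervalent iodine reagent should give the aryl ketone, with acid and ester inert.

**Step 9**
Reactants: 16 keto acid
Product: 17 (2S)‑6‑(4‑isopropyl‑2,3,5‑trimethoxyphenyl)‑7‑methoxy‑2‑(methoxycarbonyl)‑2‑methylhept‑6‑enoic acid (E/Z mixture)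
Conditions: KN(SiMe3)2 (3.1 equiv), MeOCH2PPh3Cl (2.1 equiv), THF, 0 → 40 °C; work‑up at pH 5; used without delay
Reagents that add atoms: (methoxymethyl)triphenylphosphonium chloride, COC[P+](c1ccccc1)(c1ccccc1)c1ccccc1.[Cl-]
Why: Wittig methoxymethylenation of the aryl ketone (as its potassium carboxylate) introduces C20 as a methyl enol ether, the masked α‑aryl aldehyde nucleophile, and both olefin isomers serve equally.

**Step 10**
Reactants: 17 enol ether acid
Product: 19 methyl (2S)‑2‑formyl‑6‑(4‑isopropyl‑2,3,5‑trimethoxyphenyl)‑7‑methoxy‑2‑methylhept‑6‑enoate, via acid chloride 18 (not isolated)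
Conditions: 1‑chloro‑N,N,2‑trimethylprop‑1‑en‑1‑amine, CH2Cl2, 0 °C; LiAlH(OtBu)3, THF, −78 °C
Reagents that add atoms: none
Why: The acid is converted to its chloride under neutral conditions (α‑chloroenamine reagent, no HCl, so the enol ether survives) and the bulky hydride should stop at the aldehyde (acid chloride to aldehyde reduction).

**Step 11**
Reactants: 19 aldehyde
Product: 20 methyl (2S,3E)‑2‑[4‑(4‑isopropyl‑2,3,5‑trimethoxyphenyl)‑5‑methoxypent‑4‑en‑1‑yl]‑2‑methyl‑5‑oxopent‑3‑enoate
Conditions: Ph3P=CHCHO, toluene, 90 °C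
Reagents that add atoms: (triphenylphosphoranylidene)acetaldehyde, O=CC=P(c1ccccc1)(c1ccccc1)c1ccccc1
Why: Wittig olefination with the stabilised formyl ylide should give the E‑enal, since the α‑quaternary aldehyde cannot enolise and the enol ether is inert to the neutral ylide.

**Step 12**
Reactants: 20 enol ether enal
Product: 23 methyl (4S,5R,10R)‑11,12,14‑trimethoxy‑20‑oxoabieta‑6,8,11,13‑tetraen‑19‑oate, via dihydropyran acetal 21 (not isolated), via bridged 7,20‑epoxy acetal 22 (not isolated)
Conditions: HNTf2 (0.2 equiv), CH2Cl2–(CF3)2CHOH 4:1, 0.01 M, −40 → 23 °C; Et3N quench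
Reagents that add atoms: none
Why: Proposed new method: protonation of the enal lets the enol ether carbon C10 add to C5 in a chair‑like 6‑exo‑trig transition state (ring A; a vinylogous Mukaiyama–Michael addition or asynchronous inverse‑demand hetero‑Diels–Alder reaction, giving acetal 21), the enol ether left at C6=C7 is protonated to a C7 oxocarbenium ion that the arene attacks at C8 (ring B, 6‑exo‑trig oxa‑Pictet–Spengler‑type Friedel–Crafts closure, giving the carnosol‑like bridged acetal 22), and acid‑induced opening of the benzylic C7–O bond with loss of H6 and methanol delivers the C6=C7 olefin and the C20 aldehyde. The closest known reaction types are the acid‑mediated conjugate addition of enol ethers to enals and the Bradsher cyclodehydration of 4‑arylbutanals to 1,2‑dihydronaphthalenes; new is their union in one cationic cascade on a tethered enol ether–enal–arene. C10 and C5 are set together in the ring A closure: the aryl group on C10 and the E‑enal on C5 take pseudo‑equatorial positions, so C20 becomes axial and H5 anti to it (trans A/B fusion), and only adducts with aryl and C6 gauche can go on to ring B while the reversible first step returns the others. The configuration relative to C4 should follow from the ester taking the axial position syn to C20, because it has a smaller A value than methyl and its carbonyl oxygen can stabilise the developing C20 oxocarbenium ion across the 1,3‑diaxial gap. The step needs 1,4‑ over 1,2‑addition and a single arene position: the 1,2‑mode would need an eight‑membered ring, and C8 is the only unsubstituted arene carbon and is activated by the para C12 and ortho C14 methoxy groups.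

**Step 13**
Reactants: 23 tricyclic aldehyde ester
Product: 25 (4S,5R,10R)‑11,12,14‑trimethoxyabieta‑6,8,11,13‑tetraen‑19,20‑olide, via hydroxy ester 24 (not isolated)
Conditions: NaBH4, MeOH, 0 °C; solvent exchange; PPTS (cat.), toluene, 60 °C
Reagents that add atoms: none
Why: NaBH4 reduces only the C20 aldehyde, and the C20 hydroxyl, held 1,3‑diaxial to the C19 ester on ring A, should close the bridged δ‑lactone by acid‑catalysed transesterification, which only the isomer with C19 and C20 cis can do, so any C4 epimer from step 12 is removed here.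

**Step 14**
Reactants: 25 trimethoxy lactone
Product: 27 (4S,5R,10R)‑12‑hydroxy‑11,14‑dioxoabieta‑6,8,12‑trien‑19,20‑olide, via triol 26 (not isolated)
Conditions: BBr3, CH2Cl2, −78 → 0 °C; aq. NaHCO3, air, 23 °C; acidify
Reagents that add atoms: none
Why: BBr3 cleaves the three aryl methyl ethers (Lewis acid ether cleavage) and the resulting 1,2,4‑trihydroxyarene should be autoxidised by air to the hydroxy‑p‑quinone, with the lactone and the three stereocentres untouched.

**Step 15**
Reactants: 27 hydroxyquinone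
Product: 28 (4S,5R,10R)‑12‑acetoxy‑11,14‑dioxoabieta‑6,8,12‑trien‑19,20‑olide (target, CNP0596241.1)
Conditions: Ac2O, pyridine, DMAP (cat.), CH2Cl2, 0 °C
Reagents that add atoms: acetic anhydride, CC(=O)OC(C)=O
Why: O‑Acetylation of the acidic hydroxyquinone OH, the only hydroxyl group in the molecule.

**Compound list**
1 | 1,2,4‑trimethoxybenzene | COc1ccc(OC)c(OC)c1 | starting material
2 | 2,3,6‑trimethoxyphenyllithium | [Li]c1c(OC)ccc(OC)c1OC | intermediate
3 | 2‑(2,3,6‑trimethoxyphenyl)propan‑2‑ol | COc1ccc(OC)c(C(C)(C)O)c1OC | intermediate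
4 | 2‑isopropyl‑1,3,4‑trimethoxybenzene | COc1ccc(OC)c(C(C)C)c1OC | intermediate
5 | methyl 2‑oxocyclohexane‑1‑carboxylate | COC(=O)C1CCCCC1=O | starting material
6 | tert‑butyl 2‑amino‑3‑methylbutanoate (one enantiomer; valine stereochemistry not shown in 6–9) | CC(C)C(N)C(=O)OC(C)(C)C | starting material
7 | methyl 2‑[(1‑tert‑butoxy‑3‑methyl‑1‑oxobutan‑2‑yl)amino]cyclohex‑1‑ene‑1‑carboxylate | COC(=O)C1=C(NC(C(C)C)C(=O)OC(C)(C)C)CCCC1 | intermediate
8 | N‑lithio derivative of 7 (chelated lithio enamine) | COC(=O)C1=C(N([Li])C(C(C)C)C(=O)OC(C)(C)C)CCCC1 | intermediate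
9 | methyl (1S)‑2‑[(1‑tert‑butoxy‑3‑methyl‑1‑oxobutan‑2‑yl)imino]‑1‑methylcyclohexane‑1‑carboxylate | COC(=O)[C@@]1(C)CCCCC1=NC(C(C)C)C(=O)OC(C)(C)C | intermediate
10 | methyl (1S)‑1‑methyl‑2‑oxocyclohexane‑1‑carboxylate | COC(=O)[C@@]1(C)CCCCC1=O | intermediate
11 | methyl (1S)‑1‑methyl‑2‑[(trimethylsilyl)oxy]cyclohex‑2‑ene‑1‑carboxylate | COC(=O)[C@@]1(C)CCCC=C1O[Si](C)(C)C | intermediate
12 | trimethylsilyl ester of 13 (same configuration) | O=CCCC[C@](C)(C(=O)OC)C(=O)O[Si](C)(C)C | intermediate
13 | (2S)‑2‑(methoxycarbonyl)‑2‑methyl‑6‑oxohexanoic acid | O=CCCC[C@](C)(C(=O)OC)C(=O)O | intermediate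
14 | 4‑isopropyl‑2,3,5‑trimethoxyphenyllithium | [Li]c1cc(OC)c(C(C)C)c(OC)c1OC | intermediate
15 | (2S)‑6‑hydroxy‑6‑(4‑isopropyl‑2,3,5‑trimethoxyphenyl)‑2‑(methoxycarbonyl)‑2‑methylhexanoic acid (C6 epimers) | COc1cc(C(O)CCC[C@](C)(C(=O)OC)C(=O)O)c(OC)c(OC)c1C(C)C | intermediate
16 | (2S)‑6‑(4‑isopropyl‑2,3,5‑trimethoxyphenyl)‑2‑(methoxycarbonyl)‑2‑methyl‑6‑oxohexanoic acid | COc1cc(C(=O)CCC[C@](C)(C(=O)OC)C(=O)O)c(OC)c(OC)c1C(C)C | intermediate
17 | (2S)‑6‑(4‑isopropyl‑2,3,5‑trimethoxyphenyl)‑7‑methoxy‑2‑(methoxycarbonyl)‑2‑methylhept‑6‑enoic acid (E/Z) | COC=C(CCC[C@](C)(C(=O)OC)C(=O)O)c1cc(OC)c(C(C)C)c(OC)c1OC | intermediate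
18 | acid chloride of 17 (same configuration) | COC=C(CCC[C@](C)(C(=O)OC)C(Cl)=O)c1cc(OC)c(C(C)C)c(OC)c1OC | intermediate
19 | methyl (2S)‑2‑formyl‑6‑(4‑isopropyl‑2,3,5‑trimethoxyphenyl)‑7‑methoxy‑2‑methylhept‑6‑enoate (E/Z) | COC=C(CCC[C@](C)(C(=O)OC)C=O)c1cc(OC)c(C(C)C)c(OC)c1OC | intermediate
20 | methyl (2S,3E)‑2‑[4‑(4‑isopropyl‑2,3,5‑trimethoxyphenyl)‑5‑methoxypent‑4‑en‑1‑yl]‑2‑methyl‑5‑oxopent‑3‑enoate (enol ether E/Z) | COC=C(CCC[C@](C)(C(=O)OC)/C=C/C=O)c1cc(OC)c(C(C)C)c(OC)c1OC | intermediate
21 | ring A closed 2‑methoxy‑dihydropyran acetal (O on C7 bonded to C20; C4, C5, C10 as in 23; acetal carbon as epimer mixture) | COc1cc([C@@]23CCC[C@](C)(C(=O)OC)[C@@H]2C=COC3OC)c(OC)c(OC)c1C(C)C | intermediate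
22 | methyl 7,20‑epoxy‑11,12,14,20‑tetramethoxyabieta‑8,11,13‑trien‑19‑oate (bridged acetal; C4, C5, C10 as in 23; C20 epimers) | COc1c(C(C)C)c(OC)c2c(c1OC)[C@@]13CCC[C@](C)(C(=O)OC)[C@@H]1C[C@@H]2OC3OC | intermediate
23 | methyl (4S,5R,10R)‑11,12,14‑trimethoxy‑20‑oxoabieta‑6,8,11,13‑tetraen‑19‑oate | COc1c(C(C)C)c(OC)c2c(c1OC)[C@@]1(C=O)CCC[C@](C)(C(=O)OC)[C@@H]1C=C2 | intermediate
24 | methyl (4S,5R,10R)‑20‑hydroxy‑11,12,14‑trimethoxyabieta‑6,8,11,13‑tetraen‑19‑oate | COc1c(C(C)C)c(OC)c2c(c1OC)[C@@]1(CO)CCC[C@](C)(C(=O)OC)[C@@H]1C=C2 | intermediate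
25 | (4S,5R,10R)‑11,12,14‑trimethoxyabieta‑6,8,11,13‑tetraen‑19,20‑olide | COc1c(C(C)C)c(OC)c2c(c1OC)[C@]13CCC[C@](C)(C(=O)OC1)[C@@H]3C=C2 | intermediate
26 | (4S,5R,10R)‑11,12,14‑trihydroxyabieta‑6,8,11,13‑tetraen‑19,20‑olide | Oc1c(C(C)C)c(O)c2c(c1O)[C@]13CCC[C@](C)(C(=O)OC1)[C@@H]3C=C2 | intermediate
27 | (4S,5R,10R)‑12‑hydroxy‑11,14‑dioxoabieta‑6,8,12‑trien‑19,20‑olide | OC1=C(C(C)C)C(=O)C2=C(C1=O)[C@]13CCC[C@](C)(C(=O)OC1)[C@@H]3C=C2 | intermediate
28 | (4S,5R,10R)‑12‑acetoxy‑11,14‑dioxoabieta‑6,8,12‑trien‑19,20‑olide | CC(=O)OC1=C(C(C)C)C(=O)C2=C(C1=O)[C@]13CCC[C@](C)(C(=O)OC1)[C@@H]3C=C2 | target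

**Step count**
Total steps: 15. Longest linear sequence: 13 steps (5 → 28, steps 3–15); the arene branch (steps 1–2) joins at step 7.

**Steps most likely to fail**

1. Step 12 (proposed new method). What may go wrong: the enol ether is hydrolysed or oligomerises before it adds to the hindered C5, ring A closes with poor facial selectivity relative to C4, or the cascade stalls at the bridged acetal. Fallback with known reactions, from 20 back to 23: the enol ether of 20 is hydrolysed (oxalic acid, wet THF, 0 °C) to the dialdehyde methyl (2S,3E)‑2‑[4‑(4‑isopropyl‑2,3,5‑trimethoxyphenyl)‑5‑oxopentyl]‑2‑methyl‑5‑oxopent‑3‑enoate F1. A base‑catalysed intramolecular Michael addition of the α‑aryl aldehyde to the enal (DBU 0.2 equiv, MeCN, 0 °C; reversible, so the ring A isomers can be equilibrated and separated) should give the ring A dialdehyde methyl 3‑formyl‑3‑(4‑isopropyl‑2,3,5‑trimethoxyphenyl)‑1‑methyl‑2‑(2‑oxoethyl)cyclohexane‑1‑carboxylate F2. A separate Bradsher cyclodehydration (TsOH, toluene, 60 °C) then closes ring B and gives 23.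

2. Step 7. What may go wrong: metalation at the ring position next to the other methoxy group, or enolisation of the aldehyde in place of addition. Fallback, from 4 back to 15: electrophilic bromination of 4 (NBS, MeCN, 0 °C) should go to the position para to the central methoxy group and give 1‑bromo‑3‑isopropyl‑2,4,5‑trimethoxybenzene F3, which has a single ring hydrogen left, flanked by Br and OMe. LiN(iPr)2 (THF, −78 °C) removes it, and addition of the aryllithium to the lithium salt of 13 gives (2S)‑6‑(2‑bromo‑4‑isopropyl‑3,5,6‑trimethoxyphenyl)‑6‑hydroxy‑2‑(methoxycarbonyl)‑2‑methylhexanoic acid F4. Hydrogenolysis of the C–Br bond (H2, Pd/C, Et3N, MeOH) returns 15.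

3. Step 14. What may go wrong: addition of HBr to the C6=C7 styrene or opening of the lactone by BBr3, or over‑oxidation of the triol in air. Fallback, from 25 back to 27: oxidative demethylation with (NH4)2Ce(NO3)6 (MeCN–H2O, 0 °C) should give (4S,5R,10R)‑12‑methoxy‑11,14‑dioxoabieta‑6,8,12‑trien‑19,20‑olide F5. BCl3 (CH2Cl2, −78 °C) then cleaves the vinylogous methyl ester next to the C11 carbonyl and gives 27.

**Further compounds**
F1 | step 12 | methyl (2S,3E)‑2‑[4‑(4‑isopropyl‑2,3,5‑trimethoxyphenyl)‑5‑oxopentyl]‑2‑methyl‑5‑oxopent‑3‑enoate (epimers at the aryl‑bearing carbon) | O=CC(CCC[C@](C)(C(=O)OC)/C=C/C=O)c1cc(OC)c(C(C)C)c(OC)c1OC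
F2 | step 12 | methyl 3‑formyl‑3‑(4‑isopropyl‑2,3,5‑trimethoxyphenyl)‑1‑methyl‑2‑(2‑oxoethyl)cyclohexane‑1‑carboxylate (C4, C5, C10 as in 23) | COc1cc([C@@]2(C=O)CCC[C@](C)(C(=O)OC)[C@@H]2CC=O)c(OC)c(OC)c1C(C)C
F3 | step 7 | 1‑bromo‑3‑isopropyl‑2,4,5‑trimethoxybenzene | COc1cc(Br)c(OC)c(C(C)C)c1OC
F4 | step 7 | (2S)‑6‑(2‑bromo‑4‑isopropyl‑3,5,6‑trimethoxyphenyl)‑6‑hydroxy‑2‑(methoxycarbonyl)‑2‑methylhexanoic acid (C6 epimers) | COc1c(Br)c(C(O)CCC[C@](C)(C(=O)OC)C(=O)O)c(OC)c(OC)c1C(C)C
F5 | step 14 | (4S,5R,10R)‑12‑methoxy‑11,14‑dioxoabieta‑6,8,12‑trien‑19,20‑olide | COC1=C(C(C)C)C(=O)C2=C(C1=O)[C@]13CCC[C@](C)(C(=O)OC1)[C@@H]3C=C2
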